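All constants are assumed.

The rate constant for dawn's release of product from the complex stood 3.2 times above summer's, and I wanted to know whether a larger constant also meant more product.

| setting | midnight | summer | dawn |
|---|---|---|---|
| substrate | 20 mM | 20 mM | 20 mM |
| free enzyme | 0.05 mol% | 0.05 mol% | 0.05 mol% |
| time | 20 s | 20 s | 20 s |
| remark | at 37 °C until 4.0 s, from then on at 52 °C |  |  |
| temperature |  | 37 °C | 52 °C |

    free enzyme → unfolded enzyme (k1 = 2.25 × 10⁻⁴ s⁻¹, Ea1 = 242 kJ mol⁻¹)
    substrate + free enzyme ⇌ complex (K2 = 82 L mol⁻¹, k2 = 5.83 × 10⁵ L mol⁻¹ s⁻¹, Ea2 = 8.00 kJ mol⁻¹, ΔH2 = −31.0 kJ mol⁻¹)
    complex ⇌ free enzyme + product (K3 = 0.93 M, k3 = 1820 s⁻¹, Ea3 = 65.0 kJ mol⁻¹, ΔH3 = −70.0 kJ mol⁻¹)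
    free enzyme ⇌ dormant form (K4 = 8.8, k4 = 0.215 s⁻¹, Ea4 = 68.0 kJ mol⁻¹, ΔH4 = −12.0 kJ mol⁻¹)
    (constants at 37 °C)

- the best flask by amount of product, in percent of the substrate charged; "all alike" if 1.5 percentage points covers them all (midnight / summer / dawn / all alike)
- amount of product at the end, in percent of the substrate charged, midnight
- amount of product at the end, in percent of the substrate charged, summer
- amount of product at the end, in percent of the substrate charged, dawn

- at 37 °C the constants are as listed, elsewhere as the activation energies and enthalpies make them

At the bench I would count turnovers: if the enzyme can release more than the charge of substrate within the time, expect complete conversion. The curve of c(free enzyme) falls as the dormant form fills, so I replaced it by its plateau, the charge over one plus 8.8. At 37 °C the count came to 1.86 charges. That mean was low for the first seconds, and it was generous in counting every working enzyme as complex, so I took the count as rough. Still, the rule promised that summer would finish.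

The rule stops where the way back matters, and a ratio of given constants finds that border. The product K2·K3 compares product with substrate at balance: it was 76.3 at 37 °C, and the two enthalpies lowered it to 12.5 at 52 °C. I called one over one plus that ratio the remainder, the share of the charge that stays substrate once forward and back balance; I neglected the small amount held as complex. The remainder was 1.29% in the cool flask and 7.40% in the hot one, and the margin of 1.5 percentage points lies between them. The bench rule therefore served within that margin at 37 °C and failed at 52 °C, where yield comes under thermodynamic control. My reckoning gave 98.7% for summer and 92.6% for dawn. Midnight ends at dawn's temperature, so I gave it 92.6% too, and the best flask was summer.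

The forecast gave 92.6% for midnight, 98.6% for summer and 92.5% for dawn, and named summer; with the balance as its ceiling, its question was “whether enzyme survives long enough to reach it”.

The flasks gave 92.6% at midnight, 98.6% in summer and 92.5% at dawn, with summer best. Summer kept 1.4% of its substrate at 20.0 s against a remainder of 1.29%, and the main reason for that shortfall was the undoing of complex into substrate and free enzyme: with that step struck out, summer gave >99.9% instead of 98.6%. The remainder contains no concentration, so dawn's 7.40% also stands for a dawn flask with 5.0 mM of substrate at the same loading, and that flask still held 23% unbound at 20.0 s, 16 points above it.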